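A direct plan would close ring C onto an intact ring A: thermal condensation of the α-pivaloyloxy
β-keto ester A1 with 2-methoxyresorcinol A2 would give the 7-hydroxy-8-methoxychromone A3,
carbonyl-directed C–H hydroxylation at C5 would give the 5,7-dihydroxychromone A4, and
O7-prenylation and ester cleavage would finish. Its weakest steps would be: the thermal phenol/keto
ester condensation, unprecedented for an α-acyloxy keto ester and for a resorcinol far less
nucleophilic than phloroglucinol; the peri C–H hydroxylation, in which a trivalent iodine oxidant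
would meet an electron-rich ring with a methoxy group para to the new oxygen (quinone formation);
and the acylation/deacylation steps, which would add length without adding complexity.

**New strategy.** Ring A is built last. Its atoms C5–C8 carry exactly the pattern a semisquarate delivers on thermal ring expansion: para oxygens at C5 and C8, H at C6, an alkoxy group at C7. A preformed ring C, a 2-aryl-3-silyloxypyran-4-one, is lithiated at C6 and added to a prenyl semisquarate (C8–C8a bond). After O-methylation, thermolysis opens the cyclobutenone to a dienylketene whose 6π-closure onto the pyrone forms C4a–C5. One operation thus sets 5-OH free, 7-O-prenyl and 8-OMe, already differentiated. Phenol C-acylation at 240 °C, C–H oxidation, selective O-alkylation and the acyl protecting-group detour have no counterpart, and a 6-/8-methoxy ambiguity cannot arise.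

Key step: step 7

Remark on the chemistry: the target is achiral, so no stereocentre has to be set; 3-hydroxy-4H-pyran-4-one (pyromeconic acid), the vanillyl pinacol boronate and diisopropyl squarate are taken as purchasable.

Step 1
Reactants: 1 3-hydroxy-4H-pyran-4-one (pyromeconic acid)
Product: 2 2-bromo-3-hydroxy-4H-pyran-4-one
Conditions: NBS (1.0 equiv), MeCN, 0 °C to rt, dark
Reagents that add atoms: N-bromosuccinimide, O=C1CCC(=O)N1Br
Why: Electrophilic bromination of an enol, in which C2 is the β-carbon of the C3 enol and the only enol-activated ring position (the site at which 3-hydroxy-4-pyranones undergo aldol, Mannich and halogenation reactions), so one equivalent of NBS should give the 2-bromide.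

Step 2
Reactants: 2 2-bromo-3-hydroxy-4H-pyran-4-one; 3 2-methoxy-4-(4,4,5,5-tetramethyl-1,3,2-dioxaborolan-2-yl)phenol
Product: 4 3-hydroxy-2-(4-hydroxy-3-methoxyphenyl)-4H-pyran-4-one
Conditions: 3 (1.2 equiv), Pd(PPh3)4 (5 mol%), K2CO3 (3.5 equiv), dioxane/H2O 4:1, 85 °C, Ar; acidify to pH 3
Reagents that add atoms: none
Why: Suzuki–Miyaura coupling, in which the C2–Br bond of a β-bromo enone (a vinylogous acyl bromide) adds readily to zerovalent palladium and both acidic OH groups are simply carried as potassium salts in the aqueous base.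

Step 3
Reactants: 4 3-hydroxy-2-(4-hydroxy-3-methoxyphenyl)-4H-pyran-4-one
Product: 5 3-(tert-butyldimethylsilyloxy)-2-[4-(tert-butyldimethylsilyloxy)-3-methoxyphenyl]-4H-pyran-4-one
Conditions: TBSCl (2.6 equiv), imidazole (5 equiv), DMAP (cat.), DMF, 40 °C
Reagents that add atoms: tert-butyldimethylsilyl chloride, CC(C)(C)[Si](C)(C)Cl
Why: Standard O-silylation of an enol and a phenol, with TBS ethers chosen because they carry no acidic C–H, resist a hindered lithium amide, MeOTf and 110 °C, and leave with fluoride without touching an aryl prenyl ether.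

Step 4
Reactants: 6 3,4-diisopropoxycyclobut-3-ene-1,2-dione (diisopropyl squarate)
Product: 8 3-isopropoxycyclobut-3-ene-1,2-dione, via hydroxycyclobutenone 7 (not isolated)
Conditions: LiAlH(OtBu)3 (1.05 equiv), THF, −78 to −20 °C, aq. HCl work-up; then conc. aq. HCl (few drops), CH2Cl2, rt
Reagents that add atoms: water, O
Why: Partial hydride reduction of one squarate carbonyl followed by acid-induced 1,3-transposition and hydrolysis (water adds to the alkoxy-stabilised cyclobutenyl cation and isopropanol leaves), the known preparation of semisquaric esters.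

Step 5
Reactants: 8 3-isopropoxycyclobut-3-ene-1,2-dione; 9 3-methylbut-2-en-1-ol (prenol)
Product: 10 3-(3-methylbut-2-enyloxy)cyclobut-3-ene-1,2-dione (prenyl semisquarate)
Conditions: 9 (5 equiv), iPr2NEt (0.1 equiv), PhMe, 40 °C; iPrOH and excess 9 removed under reduced pressure
Reagents that add atoms: none
Why: Vinylogous transesterification by addition–elimination at C3 of the cyclobutenedione (squarate esters exchange alkoxy groups with alcohols under mild base), in which the hindered amine avoids acid that would ionise prenol and removal of the lower-boiling isopropanol drives the equilibrium.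

Step 6
Reactants: 5 3-(tert-butyldimethylsilyloxy)-2-[4-(tert-butyldimethylsilyloxy)-3-methoxyphenyl]-4H-pyran-4-one; 10 3-(3-methylbut-2-enyloxy)cyclobut-3-ene-1,2-dione
Product: 13 4-[5-(tert-butyldimethylsilyloxy)-6-[4-(tert-butyldimethylsilyloxy)-3-methoxyphenyl]-4-oxo-4H-pyran-2-yl]-4-methoxy-3-(3-methylbut-2-enyloxy)cyclobut-2-en-1-one (racemic), via 6-lithiopyranone 11 (not isolated), via lithium cyclobutenolate 12 (not isolated)
Conditions: lithium 2,2,6,6-tetramethylpiperidide (from the amine and n-BuLi, 1.05 equiv), THF, −78 °C, 20 min; 10 (1.3 equiv), −78 °C, 30 min; MeOTf (1.5 equiv), −78 to −20 °C; aq. NaHCO3 at −20 °C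
Reagents that add atoms: methyl trifluoromethanesulfonate, COS(=O)(=O)C(F)(F)F
Why: Kinetic C–H lithiation of the γ-pyrone at C6, the acidic position next to the ring oxygen that hindered amide bases metalate in chromones and 4-pyranones (C2 is blocked by the aryl group), then the known 1,2-addition of an organolithium to the more electrophilic carbonyl of an alkoxycyclobutenedione (C2, the one outside the vinylogous ester, which places the carbinol carbon next to the prenyloxy carbon) and trapping of the tertiary alkoxide with a small excess of MeOTf, kept cold so that the far less nucleophilic pyranone carbonyl oxygen is not methylated; the quaternary centre forms racemic and is erased in step 7.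

Step 7
Reactants: 13 4-[5-(tert-butyldimethylsilyloxy)-6-[4-(tert-butyldimethylsilyloxy)-3-methoxyphenyl]-4-oxo-4H-pyran-2-yl]-4-methoxy-3-(3-methylbut-2-enyloxy)cyclobut-2-en-1-one
Product: 16 3-(tert-butyldimethylsilyloxy)-2-[4-(tert-butyldimethylsilyloxy)-3-methoxyphenyl]-5-hydroxy-8-methoxy-7-(3-methylbut-2-enyloxy)-4H-chromen-4-one, via dienylketene 14 (not isolated), via 4aH-chromenedione 15 (not isolated)
Conditions: PhMe (0.02 M, degassed), 110 °C, 1–2 h, Ar
Reagents that add atoms: none
Why: Moore-type ring expansion of a 4-alkoxy-4-(hetero)aryl- or 4-alkenylcyclobutenone (squarate benzannulation) is the closest known reaction type, here with the C5=C6 bond of a γ-pyrone as the 2π partner. Heat opens the cyclobutenone by conrotatory 4π-electrocyclic cleavage of C1–C4, and the donor 4-OMe rotates outward, which places the pyranyl group on the same side as the ketene in dienylketene 14. Ring A then closes by thermal disrotatory 6π-electrocyclisation, the electrophilic ketene carbon bonding to pyrone C5 (the nucleophilic α-carbon of the vinylogous ester) to make the C4a–C5 bond, and enolisation of the doubly activated C4a–H in 15 gives the aromatic ring with its hydrogen-bonded 5-OH. No stereocentre is created, since the racemic quaternary carbon of 13 and the transient C4a of 15 both become sp2. Regiochemistry needs no control because connectivity fixes it (ketene carbon becomes C5, the former C2–H becomes C6–H, C3–O-prenyl becomes C7, C4–OMe becomes C8), and the methyl ether excludes the furanone and quinone pathways of free 4-hydroxycyclobutenones. The selectivity that must be secured is ring opening ahead of a [3,3] shift of the allyl vinyl ether unit, which is favoured by the low opening barrier of 4-alkoxycyclobutenones at 110 °C and by the acyl-substituted vinyl terminus and gem-dimethyl allyl terminus, both of which slow a Claisen shift.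

Step 8
Reactants: 16 3-(tert-butyldimethylsilyloxy)-2-[4-(tert-butyldimethylsilyloxy)-3-methoxyphenyl]-5-hydroxy-8-methoxy-7-(3-methylbut-2-enyloxy)-4H-chromen-4-one
Product: 17 3,5-dihydroxy-2-(4-hydroxy-3-methoxyphenyl)-8-methoxy-7-(3-methylbut-2-enyloxy)-4H-chromen-4-one (CNP0210396.0)
Conditions: Bu4NF (2.5 equiv), AcOH (3 equiv), THF, 0 °C, Ar
Reagents that add atoms: none
Why: Fluoride-induced Si–O cleavage of an aryl and an enol silyl ether, buffered with acetic acid so that the flavonol is not exposed to base and air, while the aryl prenyl ether, both methyl ethers and the chromone are inert.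

## Compound list
1 | 3-hydroxy-4H-pyran-4-one (pyromeconic acid) | O=c1ccocc1O | starting material
2 | 2-bromo-3-hydroxy-4H-pyran-4-one | O=c1ccoc(Br)c1O | intermediate
3 | 2-methoxy-4-(4,4,5,5-tetramethyl-1,3,2-dioxaborolan-2-yl)phenol | COc1cc(B2OC(C)(C)C(C)(C)O2)ccc1O | starting material
4 | 3-hydroxy-2-(4-hydroxy-3-methoxyphenyl)-4H-pyran-4-one | COc1cc(-c2occc(=O)c2O)ccc1O | intermediate
5 | 3-(tert-butyldimethylsilyloxy)-2-[4-(tert-butyldimethylsilyloxy)-3-methoxyphenyl]-4H-pyran-4-one | COc1cc(-c2occc(=O)c2O[Si](C)(C)C(C)(C)C)ccc1O[Si](C)(C)C(C)(C)C | intermediate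
6 | 3,4-diisopropoxycyclobut-3-ene-1,2-dione (diisopropyl squarate) | CC(C)OC1=C(OC(C)C)C(=O)C1=O | starting material
7 | 4-hydroxy-2,3-diisopropoxycyclobut-2-en-1-one (racemic, not isolated) | CC(C)OC1=C(OC(C)C)C(O)C1=O | intermediate
8 | 3-isopropoxycyclobut-3-ene-1,2-dione | CC(C)OC1=CC(=O)C1=O | intermediate
9 | 3-methylbut-2-en-1-ol (prenol) | CC(C)=CCO | starting material
10 | 3-(3-methylbut-2-enyloxy)cyclobut-3-ene-1,2-dione | CC(C)=CCOC1=CC(=O)C1=O | intermediate
11 | 3-(tert-butyldimethylsilyloxy)-2-[4-(tert-butyldimethylsilyloxy)-3-methoxyphenyl]-6-lithio-4H-pyran-4-one (not isolated) | [Li]c1cc(=O)c(O[Si](C)(C)C(C)(C)C)c(-c2ccc(O[Si](C)(C)C(C)(C)C)c(OC)c2)o1 | intermediate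
12 | lithium 1-[5-(tert-butyldimethylsilyloxy)-6-[4-(tert-butyldimethylsilyloxy)-3-methoxyphenyl]-4-oxo-4H-pyran-2-yl]-2-(3-methylbut-2-enyloxy)-4-oxocyclobut-2-en-1-olate (racemic, not isolated) | [Li+].[O-]C1(C(OCC=C(C)C)=CC1=O)c1cc(=O)c(O[Si](C)(C)C(C)(C)C)c(-c2ccc(O[Si](C)(C)C(C)(C)C)c(OC)c2)o1 | intermediate
13 | 4-[5-(tert-butyldimethylsilyloxy)-6-[4-(tert-butyldimethylsilyloxy)-3-methoxyphenyl]-4-oxo-4H-pyran-2-yl]-4-methoxy-3-(3-methylbut-2-enyloxy)cyclobut-2-en-1-one (racemic) | COC1(C(OCC=C(C)C)=CC1=O)c1cc(=O)c(O[Si](C)(C)C(C)(C)C)c(-c2ccc(O[Si](C)(C)C(C)(C)C)c(OC)c2)o1 | intermediate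
14 | (3Z)-4-[5-(tert-butyldimethylsilyloxy)-6-[4-(tert-butyldimethylsilyloxy)-3-methoxyphenyl]-4-oxo-4H-pyran-2-yl]-4-methoxy-3-(3-methylbut-2-enyloxy)buta-1,3-dien-1-one (not isolated) | O=C=C/C(OCC=C(C)C)=C(\c1cc(=O)c(O[Si](C)(C)C(C)(C)C)c(-c2ccc(O[Si](C)(C)C(C)(C)C)c(OC)c2)o1)OC | intermediate
15 | 3-(tert-butyldimethylsilyloxy)-2-[4-(tert-butyldimethylsilyloxy)-3-methoxyphenyl]-8-methoxy-7-(3-methylbut-2-enyloxy)-4aH-chromene-4,5-dione (racemic, not isolated) | COC1=C2OC(-c3ccc(O[Si](C)(C)C(C)(C)C)c(OC)c3)=C(O[Si](C)(C)C(C)(C)C)C(=O)C2C(=O)C=C1OCC=C(C)C | intermediate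
16 | 3-(tert-butyldimethylsilyloxy)-2-[4-(tert-butyldimethylsilyloxy)-3-methoxyphenyl]-5-hydroxy-8-methoxy-7-(3-methylbut-2-enyloxy)-4H-chromen-4-one | COc1cc(-c2oc3c(OC)c(OCC=C(C)C)cc(O)c3c(=O)c2O[Si](C)(C)C(C)(C)C)ccc1O[Si](C)(C)C(C)(C)C | intermediate
17 | 3,5-dihydroxy-2-(4-hydroxy-3-methoxyphenyl)-8-methoxy-7-(3-methylbut-2-enyloxy)-4H-chromen-4-one | COc1cc(-c2oc3c(OC)c(OCC=C(C)C)cc(O)c3c(=O)c2O)ccc1O | target

Total step count: 8. Longest linear sequence: 6 steps (steps 1, 2, 3, 6, 7, 8); the semisquarate branch (steps 4, 5) joins at step 6.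

**Steps most likely to fail**

Step 6. The pyrone may be deprotonated next to the carbonyl (C5) instead of next to the ring oxygen, the lithiated pyrone may add to unmetalated pyrone before it meets 10, or methylation may take place at the pyranone carbonyl oxygen instead of the hindered alkoxide. The fallback sets out from 5 and separates metalation, addition and methylation. Zincation of 5 next to the ring oxygen with TMP2Zn·2MgCl2·2LiCl (a Lewis-acid-assisted zinc amide of the kind used for chromones and 4-pyranones), then iodine, would give 3-(tert-butyldimethylsilyloxy)-2-[4-(tert-butyldimethylsilyloxy)-3-methoxyphenyl]-6-iodo-4H-pyran-4-one F1, which can be purified and its regiochemistry checked. Iodine–magnesium exchange with iPrMgCl·LiCl at −40 °C in the absence of any amide base and addition to 10 would give the tertiary alcohol 4-hydroxy-4-(pyranyl)-3-(3-methylbut-2-enyloxy)cyclobut-2-en-1-one F2. Methylation with MeI and Ag2O, which leaves the pyranone carbonyl alone, would then return to the route at 13.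

Step 7. A [3,3] shift or ionisation of the prenyl enol ether may compete with ring opening, or the electrocyclic closure may be too slow at the temperature the prenyl group tolerates. The fallback sets out from 8 and defers the prenyl group. Alkoxy exchange of 8 with benzyl alcohol (as in step 5) would give 3-(benzyloxy)cyclobut-3-ene-1,2-dione F3. Lithiated 5 and MeOTf (as in step 6) would give the 3-benzyloxy-4-methoxycyclobutenone F4, which cannot rearrange and can be thermolysed at 140–160 °C (xylene or flow) to the 7-benzyloxy-5-hydroxy-8-methoxyflavone F5. Hydrogenolysis (H2, 10% Pd on carbon, EtOAc) would give the 5,7-dihydroxy-8-methoxyflavone F6. Prenyl bromide and K2CO3 in acetone would alkylate only the 7-OH (the 5-OH is chelated to the C4 carbonyl) and return to the route at 16.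

Step 5. The base-catalysed alkoxy exchange may stall at equilibrium, the cyclobutenedione ring may be opened by alkoxide, or the product may ionise at the prenyl–oxygen bond. The fallback sets out from 8: hydrolysis with aqueous HCl would give 3-hydroxycyclobut-3-ene-1,2-dione F7 (semisquaric acid). O-alkylation of its caesium salt (Cs2CO3) with prenyl bromide in DMF, an SN2 reaction at the primary allylic carbon in which both terminal oxygens of the anion are equivalent, would return to the route at 10.

## Further compounds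
F1 | step 6 | 3-(tert-butyldimethylsilyloxy)-2-[4-(tert-butyldimethylsilyloxy)-3-methoxyphenyl]-6-iodo-4H-pyran-4-one | Ic1cc(=O)c(O[Si](C)(C)C(C)(C)C)c(-c2ccc(O[Si](C)(C)C(C)(C)C)c(OC)c2)o1
F2 | step 6 | 4-[5-(tert-butyldimethylsilyloxy)-6-[4-(tert-butyldimethylsilyloxy)-3-methoxyphenyl]-4-oxo-4H-pyran-2-yl]-4-hydroxy-3-(3-methylbut-2-enyloxy)cyclobut-2-en-1-one (racemic) | OC1(C(OCC=C(C)C)=CC1=O)c1cc(=O)c(O[Si](C)(C)C(C)(C)C)c(-c2ccc(O[Si](C)(C)C(C)(C)C)c(OC)c2)o1
F3 | step 7 | 3-(benzyloxy)cyclobut-3-ene-1,2-dione | O=C1C=C(OCc2ccccc2)C1=O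
F4 | step 7 | 3-(benzyloxy)-4-[5-(tert-butyldimethylsilyloxy)-6-[4-(tert-butyldimethylsilyloxy)-3-methoxyphenyl]-4-oxo-4H-pyran-2-yl]-4-methoxycyclobut-2-en-1-one (racemic) | COC1(C(OCc2ccccc2)=CC1=O)c1cc(=O)c(O[Si](C)(C)C(C)(C)C)c(-c2ccc(O[Si](C)(C)C(C)(C)C)c(OC)c2)o1
F5 | step 7 | 7-(benzyloxy)-3-(tert-butyldimethylsilyloxy)-2-[4-(tert-butyldimethylsilyloxy)-3-methoxyphenyl]-5-hydroxy-8-methoxy-4H-chromen-4-one | COc1cc(-c2oc3c(OC)c(OCc4ccccc4)cc(O)c3c(=O)c2O[Si](C)(C)C(C)(C)C)ccc1O[Si](C)(C)C(C)(C)C
F6 | step 7 | 3-(tert-butyldimethylsilyloxy)-2-[4-(tert-butyldimethylsilyloxy)-3-methoxyphenyl]-5,7-dihydroxy-8-methoxy-4H-chromen-4-one | COc1cc(-c2oc3c(OC)c(O)cc(O)c3c(=O)c2O[Si](C)(C)C(C)(C)C)ccc1O[Si](C)(C)C(C)(C)C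
F7 | step 5 | 3-hydroxycyclobut-3-ene-1,2-dione (semisquaric acid) | O=C1C=C(O)C1=O
A1 | direct plan | ethyl 3-[3-methoxy-4-(pivaloyloxy)phenyl]-3-oxo-2-(pivaloyloxy)propanoate (racemic) | CCOC(=O)C(OC(=O)C(C)(C)C)C(=O)c1ccc(OC(=O)C(C)(C)C)c(OC)c1
A2 | direct plan | 2-methoxybenzene-1,3-diol (2-methoxyresorcinol) | COc1c(O)cccc1O
A3 | direct plan | 7-hydroxy-8-methoxy-2-[3-methoxy-4-(pivaloyloxy)phenyl]-4-oxo-4H-chromen-3-yl pivalate | COc1cc(-c2oc3c(OC)c(O)ccc3c(=O)c2OC(=O)C(C)(C)C)ccc1OC(=O)C(C)(C)C
A4 | direct plan | 5,7-dihydroxy-8-methoxy-2-[3-methoxy-4-(pivaloyloxy)phenyl]-4-oxo-4H-chromen-3-yl pivalate | COc1cc(-c2oc3c(OC)c(O)cc(O)c3c(=O)c2OC(=O)C(C)(C)C)ccc1OC(=O)C(C)(C)C
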